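**Plan**

1. Numbering and target: ansa chain C1 (amide C=O) to C15 (carbinol), ring carbons C16–C21 (chain on C16, N on C20). The structure is read as 15-hydroxy, 11,12-dimethoxy, 7-carbamate, 2E,4Z,8E and 6S,7R,10S,11R,12S,14S,15R.
2. Cuts, last to first: quinone to the 18,21-dimethoxyarene; carbamate off; N–C20 (ring-closing aryl amidation); C2=C3 and C4=C5 (Wittig, Still–Gennari); C6–C7 (aldol); C8=C9 (Wittig); C15–C16 (aryllithium on a Weinreb amide); C12–C13 (ketyl–methacrylate coupling); C10–C11 (aldol).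
3. Enabling feature: the oxygens on C12 and C15 are 1,4-related through C13 and the methyl-bearing C14. C12–C15 can therefore be carried as a cis α-methyl γ-butyrolactone (ring O–C15(=O)–C14–C13–C12), which SmI2 builds from a C9–C12 α-methoxy aldehyde and methyl methacrylate.
4. Forward order: C9–C12 aldehyde, then the temporary lactone (first ring), Weinreb amide, arene joined at C15, chain grown from C9 to C1, 19-membered lactam (second ring), carbamate, quinone, free 15-OH.
5. Stereochemistry: C10/C11 from a boron-mediated and C6/C7 from a titanium-mediated Evans syn aldol with the same (R)-oxazolidinone; C12 from Felkin–Anh addition of the non-chelated ketyl; C14 from protonation of the lactone enolate; C15 from a CBS reduction; olefin geometry from stabilised Wittig reagents (E) and the Still–Gennari reagent (Z).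

Key step: step 6

**Route**

Step 1
Reactants: 1 (R)-4-benzyl-3-propanoyl-1,3-oxazolidin-2-one; 2 acrolein
Product: 4 (R)-4-benzyl-3-[(2R,3S)-3-hydroxy-2-methylpent-4-enoyl]-1,3-oxazolidin-2-one, via boron enolate 3 (not isolated)
Conditions: Bu2BOTf, Et3N, CH2Cl2, −78 to 0 °C; 2, −78 to 0 °C; then pH 7 buffer, MeOH, H2O2, 0 °C
Reagents that add atoms: none
Why: Evans syn aldol reaction; the Z boron enolate reacts through a closed chair transition state whose face is fixed by the benzyl group of the auxiliary, which should set C10 and C11 syn in the required absolute sense.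

Step 2
Reactants: 4 (R)-4-benzyl-3-[(2R,3S)-3-hydroxy-2-methylpent-4-enoyl]-1,3-oxazolidin-2-one
Product: 5 (R)-4-benzyl-3-[(2R,3S)-3-methoxy-2-methylpent-4-enoyl]-1,3-oxazolidin-2-one
Conditions: Me3OBF4, 1,8-bis(dimethylamino)naphthalene, CH2Cl2, rt
Reagents that add atoms: trimethyloxonium tetrafluoroborate, C[O+](C)C.F[B-](F)(F)F
Why: O-alkylation with an oxonium salt under non-basic conditions should methylate the aldol hydroxyl without retro-aldol cleavage or epimerisation at C10.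

Step 3
Reactants: 5 (R)-4-benzyl-3-[(2R,3S)-3-methoxy-2-methylpent-4-enoyl]-1,3-oxazolidin-2-one
Product: 6 (2S,3S)-3-methoxy-2-methylpent-4-en-1-ol
Conditions: LiBH4, MeOH (1 equiv), Et2O, 0 °C
Reagents that add atoms: none
Why: reductive cleavage of the N-acyl oxazolidinone by borohydride attack at the exocyclic carbonyl should give the C9 primary alcohol and release the auxiliary.

Step 4
Reactants: 6 (2S,3S)-3-methoxy-2-methylpent-4-en-1-ol
Product: 7 (3S,4S)-3-methoxy-5-[(4-methoxybenzyl)oxy]-4-methylpent-1-ene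
Conditions: NaH, 4-methoxybenzyl chloride, Bu4NI (cat.), DMF, 0 °C to rt
Reagents that add atoms: 4-methoxybenzyl chloride, COc1ccc(CCl)cc1
Why: Williamson ether synthesis on an unhindered primary alkoxide; no base-sensitive group is present.

Step 5
Reactants: 7 (3S,4S)-3-methoxy-5-[(4-methoxybenzyl)oxy]-4-methylpent-1-ene
Product: 9 (2R,3S)-2-methoxy-4-[(4-methoxybenzyl)oxy]-3-methylbutanal, via ozonide 8 (not isolated)
Conditions: O3 (stopped at first excess), CH2Cl2, −78 °C; then PPh3, −78 °C to rt; 9 used crude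
Reagents that add atoms: ozone, [O-][O+]=O
Why: ozonolysis with reductive work-up; the terminal vinyl group should react far faster than the anisyl ring at −78 °C, and the neutral work-up leaves the α-methoxy aldehyde unepimerised.

Step 6
Reactants: 9 (2R,3S)-2-methoxy-4-[(4-methoxybenzyl)oxy]-3-methylbutanal; 10 methyl methacrylate
Product: 14 (3S,5S)-5-{(1R,2S)-1-methoxy-3-[(4-methoxybenzyl)oxy]-2-methylpropyl}-3-methyloxolan-2-one (cis lactone spanning C12–C15), via samarium alkoxide 11 (not isolated), via lactone epimers 12 (not isolated), via lithium enolate 13 (not isolated)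
Conditions: SmI2 (2.5 equiv), HMPA, t-BuOH (2 equiv), THF, −78 °C, slow addition of 9 with 10 (3 equiv); aq. NH4Cl work-up; then LiN(i-Pr)2, THF, −78 °C; 2,6-di-tert-butylphenol, −78 °C; aq. NH4Cl
Reagents that add atoms: none
Why: Divalent samarium should reduce aldehyde 9 to a ketyl that adds to the unsubstituted terminus (C13) of the methacrylate, and a second electron turns the α-ester radical into a samarium enolate that t-BuOH protonates at C14 to give alkoxide 11. The C12 alkoxide then closes the five-membered ring by 5-exo-trig acyl substitution at the ester carbonyl with loss of methoxide. The closest known reaction is the SmI2-mediated reductive coupling of aldehydes with acrylates and methacrylates to γ-butyrolactones. C12 is set in the C–C bond formation by Felkin–Anh approach anti to the C11 methoxy group; HMPA saturates the samarium so that no five-membered chelate with the methoxy oxygen, which would lead to the 11,12-syn isomer, should form. C14 is not expected to be controlled in the open-chain protonation, so crude lactones 12 are converted into enolate 13 and protonated by the bulky phenol on the face opposite the C12 side chain, which places the methyl cis, the arrangement also favoured at equilibrium. The step needs cross-coupling to outrun pinacol dimerisation and reductive loss of the α-methoxy group, which excess acceptor, slow addition of 9 and low temperature should secure, while the α-methoxy stereocentre next to the ketyl carbon is the substrate element that directs the facial choice.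

Step 7
Reactants: 14 (3S,5S)-5-{(1R,2S)-1-methoxy-3-[(4-methoxybenzyl)oxy]-2-methylpropyl}-3-methyloxolan-2-one
Product: 15 (2S,4S,5R,6S)-4-hydroxy-N,5-dimethoxy-7-[(4-methoxybenzyl)oxy]-N,2,6-trimethylheptanamide
Conditions: MeNH(OMe)·HCl, AlMe3, CH2Cl2, 0 °C to rt; cold aqueous work-up; used crude at once
Reagents that add atoms: N,O-dimethylhydroxylamine hydrochloride, CNOC.Cl
Why: Weinreb aminolysis of a lactone by an aluminium amide; the Lewis-acidic, non-enolising conditions should leave C14 intact, and immediate use limits relactonisation of the γ-hydroxy amide.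

Step 8
Reactants: 15 (2S,4S,5R,6S)-4-hydroxy-N,5-dimethoxy-7-[(4-methoxybenzyl)oxy]-N,2,6-trimethylheptanamide
Product: 16 (2S,4S,5R,6S)-N,4,5-trimethoxy-7-[(4-methoxybenzyl)oxy]-N,2,6-trimethylheptanamide
Conditions: Me3OBF4, 1,8-bis(dimethylamino)naphthalene, CH2Cl2, 0 °C to rt
Reagents that add atoms: trimethyloxonium tetrafluoroborate, C[O+](C)C.F[B-](F)(F)F
Why: oxonium-salt O-methylation without forming an alkoxide should cap the C12 hydroxyl before it can re-close the lactone and without enolising the amide.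

Step 9
Reactants: 17 2,6-dibromo-4-methoxyphenol
Product: 18 1,3-dibromo-2,5-dimethoxybenzene
Conditions: MeI, K2CO3, acetone, reflux
Reagents that add atoms: iodomethane, CI
Why: Williamson methylation of a phenoxide; the acidic dibromophenol is alkylated cleanly.

Step 10
Reactants: 16 (2S,4S,5R,6S)-N,4,5-trimethoxy-7-[(4-methoxybenzyl)oxy]-N,2,6-trimethylheptanamide; 18 1,3-dibromo-2,5-dimethoxybenzene
Product: 20 (2S,4S,5R,6S)-1-(3-bromo-2,5-dimethoxyphenyl)-4,5-dimethoxy-7-[(4-methoxybenzyl)oxy]-2,6-dimethylheptan-1-one, via aryllithium 19 (not isolated)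
Conditions: 18, n-BuLi (1 equiv), THF, −78 °C; then 16, −78 to −20 °C; aq. NH4Cl
Reagents that add atoms: none
Why: bromine–lithium exchange at one of two equivalent bromines followed by Weinreb ketone synthesis; the chelated tetrahedral adduct should stop at the ketone, and the second bromine stays for the ring closure at C20.

Step 11
Reactants: 20 (2S,4S,5R,6S)-1-(3-bromo-2,5-dimethoxyphenyl)-4,5-dimethoxy-7-[(4-methoxybenzyl)oxy]-2,6-dimethylheptan-1-one
Product: 21 (1R,2S,4S,5R,6S)-1-(3-bromo-2,5-dimethoxyphenyl)-4,5-dimethoxy-7-[(4-methoxybenzyl)oxy]-2,6-dimethylheptan-1-ol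
Conditions: 1-methyl-3,3-diphenyltetrahydro-1H,3H-pyrrolo[1,2-c][1,3,2]oxazaborole (0.5 equiv, one enantiomer), BH3·SMe2, THF, −20 °C; MeOH quench
Reagents that add atoms: none
Why: Corey–Bakshi–Shibata reduction; with the aryl group as the large substituent the appropriate catalyst enantiomer should deliver hydride to give the 15R carbinol (14,15-syn), catalyst control overriding the weak opposite Felkin bias of the α-methyl ketone.

Step 12
Reactants: 21 (1R,2S,4S,5R,6S)-1-(3-bromo-2,5-dimethoxyphenyl)-4,5-dimethoxy-7-[(4-methoxybenzyl)oxy]-2,6-dimethylheptan-1-ol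
Product: 22 [(1R,2S,4S,5R,6S)-1-(3-bromo-2,5-dimethoxyphenyl)-4,5-dimethoxy-7-[(4-methoxybenzyl)oxy]-2,6-dimethylheptyl]oxy(tert-butyl)dimethylsilane
Conditions: TBSOTf, 2,6-lutidine, CH2Cl2, 0 °C
Reagents that add atoms: tert-butyldimethylsilyl trifluoromethanesulfonate, CC(C)(C)[Si](C)(C)OS(=O)(=O)C(F)(F)F
Why: silylation with a silyl triflate is reactive enough for the hindered benzylic C15 alcohol and gives an ether that should last to the final step.

Step 13
Reactants: 22 [(1R,2S,4S,5R,6S)-1-(3-bromo-2,5-dimethoxyphenyl)-4,5-dimethoxy-7-[(4-methoxybenzyl)oxy]-2,6-dimethylheptyl]oxy(tert-butyl)dimethylsilane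
Product: 23 (2S,3R,4S,6S,7R)-7-(3-bromo-2,5-dimethoxyphenyl)-7-(tert-butyldimethylsilyloxy)-3,4-dimethoxy-2,6-dimethylheptan-1-ol
Conditions: DDQ, CH2Cl2/pH 7 buffer, 0 °C
Reagents that add atoms: none
Why: oxidative cleavage of the 4-methoxybenzyl ether by DDQ; the brominated, hindered dimethoxyarene with its silylated benzylic position should be much slower to oxidise than the anisyl ether.

Step 14
Reactants: 23 (2S,3R,4S,6S,7R)-7-(3-bromo-2,5-dimethoxyphenyl)-7-(tert-butyldimethylsilyloxy)-3,4-dimethoxy-2,6-dimethylheptan-1-ol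
Product: 24 (2R,3R,4S,6S,7R)-7-(3-bromo-2,5-dimethoxyphenyl)-7-(tert-butyldimethylsilyloxy)-3,4-dimethoxy-2,6-dimethylheptanal
Conditions: Dess–Martin periodinane, NaHCO3, CH2Cl2, 0 °C to rt; used crude
Reagents that add atoms: none
Why: Dess–Martin oxidation under buffered conditions should give the C9 aldehyde without epimerising C10 or eliminating the C11 methoxy group.

Step 15
Reactants: 24 (2R,3R,4S,6S,7R)-7-(3-bromo-2,5-dimethoxyphenyl)-7-(tert-butyldimethylsilyloxy)-3,4-dimethoxy-2,6-dimethylheptanal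
Product: 25 (2E,4S,5R,6S,8S,9R)-9-(3-bromo-2,5-dimethoxyphenyl)-9-(tert-butyldimethylsilyloxy)-5,6-dimethoxy-2,4,8-trimethylnon-2-enal
Conditions: Ph3P=C(Me)CHO, toluene, 80 °C
Reagents that add atoms: 2-(triphenylphosphoranylidene)propanal, CC(C=O)=P(c1ccccc1)(c1ccccc1)c1ccccc1
Why: Wittig olefination with a stabilised formyl ylide should give the E trisubstituted C8=C9 enal directly, and the enal product is less reactive towards the ylide than the starting aldehyde.

Step 16
Reactants: 25 (2E,4S,5R,6S,8S,9R)-9-(3-bromo-2,5-dimethoxyphenyl)-9-(tert-butyldimethylsilyloxy)-5,6-dimethoxy-2,4,8-trimethylnon-2-enal; 1 (R)-4-benzyl-3-propanoyl-1,3-oxazolidin-2-one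
Product: 27 (R)-4-benzyl-3-[(2R,3R,4E,6S,7R,8S,10S,11R)-11-(3-bromo-2,5-dimethoxyphenyl)-11-(tert-butyldimethylsilyloxy)-3-hydroxy-7,8-dimethoxy-2,4,6,10-tetramethylundec-4-enoyl]-1,3-oxazolidin-2-one, via chlorotitanium enolate 26 (not isolated)
Conditions: 1 (1.5 equiv), TiCl4, i-Pr2NEt, N-methylpyrrolidin-2-one, CH2Cl2, 0 °C; then 25, −78 to 0 °C; aq. NH4Cl
Reagents that add atoms: none
Why: Evans syn aldol reaction through the Z chlorotitanium enolate made by soft enolisation with TiCl4 and amine; the chair transition state is steered by the benzyl group of the auxiliary in the same sense as in step 1 and the enal has no α-stereocentre to oppose it, so C6 and C7 should be set syn (6S,7R in the target), while the non-oxidative work-up spares the electron-rich arene.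

Step 17
Reactants: 27 (R)-4-benzyl-3-[(2R,3R,4E,6S,7R,8S,10S,11R)-11-(3-bromo-2,5-dimethoxyphenyl)-11-(tert-butyldimethylsilyloxy)-3-hydroxy-7,8-dimethoxy-2,4,6,10-tetramethylundec-4-enoyl]-1,3-oxazolidin-2-one
Product: 28 (R)-4-benzyl-3-[(2R,3R,4E,6S,7R,8S,10S,11R)-11-(3-bromo-2,5-dimethoxyphenyl)-11-(tert-butyldimethylsilyloxy)-7,8-dimethoxy-2,4,6,10-tetramethyl-3-(triethylsilyloxy)undec-4-enoyl]-1,3-oxazolidin-2-one
Conditions: TESOTf, 2,6-lutidine, CH2Cl2, −78 °C
Reagents that add atoms: triethylsilyl trifluoromethanesulfonate, CC[Si](CC)(CC)OS(=O)(=O)C(F)(F)F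
Why: silyl triflate protection of the C7 hydroxyl as a triethylsilyl ether, chosen so that it can later be removed while the C15 tert-butyldimethylsilyl ether stays.

Step 18
Reactants: 28 (R)-4-benzyl-3-[(2R,3R,4E,6S,7R,8S,10S,11R)-11-(3-bromo-2,5-dimethoxyphenyl)-11-(tert-butyldimethylsilyloxy)-7,8-dimethoxy-2,4,6,10-tetramethyl-3-(triethylsilyloxy)undec-4-enoyl]-1,3-oxazolidin-2-one
Product: 29 (2S,3R,4E,6S,7R,8S,10S,11R)-11-(3-bromo-2,5-dimethoxyphenyl)-11-(tert-butyldimethylsilyloxy)-7,8-dimethoxy-2,4,6,10-tetramethyl-3-(triethylsilyloxy)undec-4-en-1-ol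
Conditions: LiBH4, MeOH (1 equiv), THF, 0 °C
Reagents that add atoms: none
Why: reductive removal of the oxazolidinone by borohydride should give the C5 primary alcohol without touching the silyl ethers or the aryl bromide.

Step 19
Reactants: 29 (2S,3R,4E,6S,7R,8S,10S,11R)-11-(3-bromo-2,5-dimethoxyphenyl)-11-(tert-butyldimethylsilyloxy)-7,8-dimethoxy-2,4,6,10-tetramethyl-3-(triethylsilyloxy)undec-4-en-1-ol
Product: 30 (2R,3R,4E,6S,7R,8S,10S,11R)-11-(3-bromo-2,5-dimethoxyphenyl)-11-(tert-butyldimethylsilyloxy)-7,8-dimethoxy-2,4,6,10-tetramethyl-3-(triethylsilyloxy)undec-4-enal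
Conditions: Dess–Martin periodinane, NaHCO3, CH2Cl2, 0 °C; used crude
Reagents that add atoms: none
Why: Dess–Martin oxidation should give the C5 aldehyde under neutral conditions that do not epimerise C6.

Step 20
Reactants: 30 (2R,3R,4E,6S,7R,8S,10S,11R)-11-(3-bromo-2,5-dimethoxyphenyl)-11-(tert-butyldimethylsilyloxy)-7,8-dimethoxy-2,4,6,10-tetramethyl-3-(triethylsilyloxy)undec-4-enal
Product: 31 methyl (2Z,4S,5R,6E,8S,9R,10S,12S,13R)-13-(3-bromo-2,5-dimethoxyphenyl)-13-(tert-butyldimethylsilyloxy)-9,10-dimethoxy-4,6,8,12-tetramethyl-5-(triethylsilyloxy)trideca-2,6-dienoate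
Conditions: (CF3CH2O)2P(O)CH2CO2Me, KN(SiMe3)2, 18-crown-6, THF, −78 °C
Reagents that add atoms: methyl bis(2,2,2-trifluoroethyl)phosphonoacetate, COC(=O)CP(=O)(OCC(F)(F)F)OCC(F)(F)F
Why: Still–Gennari olefination; fast irreversible elimination from the kinetically formed adduct of the trifluoroethyl phosphonate should give the Z C4=C5 enoate at −78 °C without epimerising C6.

Step 21
Reactants: 31 methyl (2Z,4S,5R,6E,8S,9R,10S,12S,13R)-13-(3-bromo-2,5-dimethoxyphenyl)-13-(tert-butyldimethylsilyloxy)-9,10-dimethoxy-4,6,8,12-tetramethyl-5-(triethylsilyloxy)trideca-2,6-dienoate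
Product: 32 (2Z,4S,5R,6E,8S,9R,10S,12S,13R)-13-(3-bromo-2,5-dimethoxyphenyl)-13-(tert-butyldimethylsilyloxy)-9,10-dimethoxy-4,6,8,12-tetramethyl-5-(triethylsilyloxy)trideca-2,6-dien-1-ol
Conditions: i-Bu2AlH, CH2Cl2, −78 °C
Reagents that add atoms: none
Why: 1,2-reduction of the enoate by the aluminium hydride should give the Z allylic alcohol with the double bond geometry retained.

Step 22
Reactants: 32 (2Z,4S,5R,6E,8S,9R,10S,12S,13R)-13-(3-bromo-2,5-dimethoxyphenyl)-13-(tert-butyldimethylsilyloxy)-9,10-dimethoxy-4,6,8,12-tetramethyl-5-(triethylsilyloxy)trideca-2,6-dien-1-ol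
Product: 34 ethyl (2E,4Z,6S,7R,8E,10S,11R,12S,14S,15R)-15-(3-bromo-2,5-dimethoxyphenyl)-15-(tert-butyldimethylsilyloxy)-11,12-dimethoxy-2,6,8,10,14-pentamethyl-7-(triethylsilyloxy)pentadeca-2,4,8-trienoate, via Z-enal 33 (not isolated)
Conditions: MnO2 (activated, excess), Ph3P=C(Me)CO2Et, CH2Cl2, rt
Reagents that add atoms: ethyl 2-(triphenylphosphoranylidene)propanoate, CCOC(=O)C(C)=P(c1ccccc1)(c1ccccc1)c1ccccc1
Why: tandem allylic oxidation and Wittig olefination; the Z-enal is trapped as it forms, which should limit its isomerisation, and the stabilised ylide gives the 2E double bond.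

Step 23
Reactants: 34 ethyl (2E,4Z,6S,7R,8E,10S,11R,12S,14S,15R)-15-(3-bromo-2,5-dimethoxyphenyl)-15-(tert-butyldimethylsilyloxy)-11,12-dimethoxy-2,6,8,10,14-pentamethyl-7-(triethylsilyloxy)pentadeca-2,4,8-trienoate
Product: 35 (2E,4Z,6S,7R,8E,10S,11R,12S,14S,15R)-15-(3-bromo-2,5-dimethoxyphenyl)-15-(tert-butyldimethylsilyloxy)-11,12-dimethoxy-2,6,8,10,14-pentamethyl-7-(triethylsilyloxy)pentadeca-2,4,8-trienoic acid
Conditions: LiOH, THF/MeOH/H2O, rt; then dilute HCl to pH 4, 0 °C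
Reagents that add atoms: lithium hydroxide, [Li+].[OH-]
Why: saponification of the dienoate; hydroxide should not disturb the silyl ethers or the diene geometry at room temperature.

Step 24
Reactants: 35 (2E,4Z,6S,7R,8E,10S,11R,12S,14S,15R)-15-(3-bromo-2,5-dimethoxyphenyl)-15-(tert-butyldimethylsilyloxy)-11,12-dimethoxy-2,6,8,10,14-pentamethyl-7-(triethylsilyloxy)pentadeca-2,4,8-trienoic acid
Product: 37 (2E,4Z,6S,7R,8E,10S,11R,12S,14S,15R)-15-(3-bromo-2,5-dimethoxyphenyl)-15-(tert-butyldimethylsilyloxy)-11,12-dimethoxy-2,6,8,10,14-pentamethyl-7-(triethylsilyloxy)pentadeca-2,4,8-trienamide, via mixed anhydride 36 (not isolated)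
Conditions: i-BuOCOCl, Et3N, THF, −15 °C; then NH3 (gas), −15 °C to rt
Reagents that add atoms: ammonia, N
Why: mixed carbonic anhydride activation and ammonolysis; ammonia should attack the less hindered, more electrophilic acyl carbon of the dienoyl unit to give the primary amide.

Step 25
Reactants: 37 (2E,4Z,6S,7R,8E,10S,11R,12S,14S,15R)-15-(3-bromo-2,5-dimethoxyphenyl)-15-(tert-butyldimethylsilyloxy)-11,12-dimethoxy-2,6,8,10,14-pentamethyl-7-(triethylsilyloxy)pentadeca-2,4,8-trienamide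
Product: 38 19-membered macrolactam (N–C20 bond closed) carrying the 18,21-dimethoxyarene with 15-O-tert-butyldimethylsilyl and 7-O-triethylsilyl ethers (2E,4Z,8E; 6S,7R,10S,11R,12S,14S,15R)
Conditions: CuI (0.5 equiv), N,N′-dimethylethane-1,2-diamine, K2CO3, toluene, 100 °C, high dilution
Reagents that add atoms: none
Why: intramolecular Goldberg N-arylation of a primary amide with an aryl bromide under diamine-ligated copper catalysis; high dilution should favour closure of the 19-membered ring over oligomers.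

Step 26
Reactants: 38 19-membered macrolactam with 15-O-tert-butyldimethylsilyl and 7-O-triethylsilyl ethers
Product: 39 7-hydroxy macrolactam (18,21-dimethoxyarene; 15-O-tert-butyldimethylsilyl ether retained)
Conditions: pyridinium p-toluenesulfonate (cat.), MeOH/CH2Cl2, 0 °C to rt
Reagents that add atoms: none
Why: acid-catalysed methanolysis should remove the triethylsilyl ether selectively, because the bulkier silyl group on the hindered benzylic C15 oxygen solvolyses much more slowly.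

Step 27
Reactants: 39 7-hydroxy macrolactam
Product: 41 7-O-carbamoyl macrolactam (18,21-dimethoxyarene; 15-O-tert-butyldimethylsilyl ether), via trichloroacetyl carbamate 40 (not isolated)
Conditions: Cl3CC(O)NCO, CH2Cl2, 0 °C; then K2CO3, MeOH, rt
Reagents that add atoms: trichloroacetyl isocyanate, O=C=NC(=O)C(Cl)(Cl)Cl
Why: carbamoylation by addition of the C7 alcohol to the acyl isocyanate followed by methanolysis of the trichloroacetyl group; the hindered anilide N–H should not compete at 0 °C.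

Step 28
Reactants: 41 7-O-carbamoyl macrolactam
Product: 42 15-O-tert-butyldimethylsilyl ether of the target quinone
Conditions: (NH4)2Ce(NO3)6, MeCN/H2O, 0 °C
Reagents that add atoms: water, O
Why: oxidative demethylation with (NH4)2Ce(NO3)6; the two methoxy groups are para on the amido-substituted ring, so only the 1,4-benzoquinone with carbonyls at C18 and C21 can form.

Step 29
Reactants: 42 15-O-tert-butyldimethylsilyl ether of the target quinone
Product: 43 CNP0557283.1 (target)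
Conditions: HF·pyridine, pyridine, THF, 0 °C to rt
Reagents that add atoms: none
Why: fluoride-mediated desilylation under buffered acidic conditions should free the C15 hydroxyl without harming the quinone, the carbamate or the diene.

**Compound list**

1 | (R)-4-benzyl-3-propanoyl-1,3-oxazolidin-2-one | CCC(=O)N1[C@H](Cc2ccccc2)COC1=O | starting material
2 | acrolein | C=CC=O | starting material
3 | Z dibutylboron enolate of 1 | CCCCB(CCCC)O/C(=C\C)N1[C@H](Cc2ccccc2)COC1=O | intermediate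
4 | (R)-4-benzyl-3-[(2R,3S)-3-hydroxy-2-methylpent-4-enoyl]-1,3-oxazolidin-2-one | C=C[C@H](O)[C@@H](C)C(=O)N1[C@H](Cc2ccccc2)COC1=O | intermediate
5 | (R)-4-benzyl-3-[(2R,3S)-3-methoxy-2-methylpent-4-enoyl]-1,3-oxazolidin-2-one | C=C[C@H](OC)[C@@H](C)C(=O)N1[C@H](Cc2ccccc2)COC1=O | intermediate
6 | (2S,3S)-3-methoxy-2-methylpent-4-en-1-ol | C=C[C@H](OC)[C@@H](C)CO | intermediate
7 | (3S,4S)-3-methoxy-5-[(4-methoxybenzyl)oxy]-4-methylpent-1-ene | C=C[C@H](OC)[C@@H](C)COCc1ccc(OC)cc1 | intermediate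
8 | 3-{(1R,2S)-1-methoxy-3-[(4-methoxybenzyl)oxy]-2-methylpropyl}-1,2,4-trioxolane (ozonide; ring carbon unresolved) | C1(OCOO1)[C@H](OC)[C@@H](C)COCc1ccc(OC)cc1 | intermediate
9 | (2R,3S)-2-methoxy-4-[(4-methoxybenzyl)oxy]-3-methylbutanal (C9–C12) | O=C[C@H](OC)[C@@H](C)COCc1ccc(OC)cc1 | intermediate
10 | methyl methacrylate (C13–C15) | C=C(C)C(=O)OC | starting material
11 | methyl (4S,5R,6S)-4-hydroxy-5-methoxy-7-[(4-methoxybenzyl)oxy]-2,6-dimethylheptanoate, present as its samarium alkoxide, C2 unresolved (drawn as the free alcohol) | COC(=O)C(C)C[C@H](O)[C@H](OC)[C@@H](C)COCc1ccc(OC)cc1 | intermediate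
12 | (5S)-5-{(1R,2S)-1-methoxy-3-[(4-methoxybenzyl)oxy]-2-methylpropyl}-3-methyloxolan-2-one, both C14 epimers | CC1C[C@H](OC1=O)[C@H](OC)[C@@H](C)COCc1ccc(OC)cc1 | intermediate
13 | lithium enolate of 12 | CC1=C(O[Li])O[C@@H](C1)[C@H](OC)[C@@H](C)COCc1ccc(OC)cc1 | intermediate
14 | (3S,5S)-5-{(1R,2S)-1-methoxy-3-[(4-methoxybenzyl)oxy]-2-methylpropyl}-3-methyloxolan-2-one (cis lactone) | C[C@H]1C[C@H](OC1=O)[C@H](OC)[C@@H](C)COCc1ccc(OC)cc1 | intermediate
15 | (2S,4S,5R,6S)-4-hydroxy-N,5-dimethoxy-7-[(4-methoxybenzyl)oxy]-N,2,6-trimethylheptanamide | CON(C)C(=O)[C@@H](C)C[C@H](O)[C@H](OC)[C@@H](C)COCc1ccc(OC)cc1 | intermediate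
16 | (2S,4S,5R,6S)-N,4,5-trimethoxy-7-[(4-methoxybenzyl)oxy]-N,2,6-trimethylheptanamide | CON(C)C(=O)[C@@H](C)C[C@H](OC)[C@H](OC)[C@@H](C)COCc1ccc(OC)cc1 | intermediate
17 | 2,6-dibromo-4-methoxyphenol | COc1cc(Br)c(O)c(Br)c1 | starting material
18 | 1,3-dibromo-2,5-dimethoxybenzene | COc1cc(Br)c(OC)c(Br)c1 | intermediate
19 | (3-bromo-2,5-dimethoxyphenyl)lithium | [Li]c1cc(OC)cc(Br)c1OC | intermediate
20 | (2S,4S,5R,6S)-1-(3-bromo-2,5-dimethoxyphenyl)-4,5-dimethoxy-7-[(4-methoxybenzyl)oxy]-2,6-dimethylheptan-1-one | COc1cc(Br)c(OC)c(c1)C(=O)[C@@H](C)C[C@H](OC)[C@H](OC)[C@@H](C)COCc1ccc(OC)cc1 | intermediate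
21 | (1R,2S,4S,5R,6S)-1-(3-bromo-2,5-dimethoxyphenyl)-4,5-dimethoxy-7-[(4-methoxybenzyl)oxy]-2,6-dimethylheptan-1-ol | COc1cc(Br)c(OC)c(c1)[C@H](O)[C@@H](C)C[C@H](OC)[C@H](OC)[C@@H](C)COCc1ccc(OC)cc1 | intermediate
22 | tert-butyldimethylsilyl ether of 21 | COc1cc(Br)c(OC)c(c1)[C@H](O[Si](C)(C)C(C)(C)C)[C@@H](C)C[C@H](OC)[C@H](OC)[C@@H](C)COCc1ccc(OC)cc1 | intermediate
23 | (2S,3R,4S,6S,7R)-7-(3-bromo-2,5-dimethoxyphenyl)-7-(tert-butyldimethylsilyloxy)-3,4-dimethoxy-2,6-dimethylheptan-1-ol | COc1cc(Br)c(OC)c(c1)[C@H](O[Si](C)(C)C(C)(C)C)[C@@H](C)C[C@H](OC)[C@H](OC)[C@@H](C)CO | intermediate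
24 | (2R,3R,4S,6S,7R)-7-(3-bromo-2,5-dimethoxyphenyl)-7-(tert-butyldimethylsilyloxy)-3,4-dimethoxy-2,6-dimethylheptanal | COc1cc(Br)c(OC)c(c1)[C@H](O[Si](C)(C)C(C)(C)C)[C@@H](C)C[C@H](OC)[C@H](OC)[C@@H](C)C=O | intermediate
25 | (2E,4S,5R,6S,8S,9R)-9-(3-bromo-2,5-dimethoxyphenyl)-9-(tert-butyldimethylsilyloxy)-5,6-dimethoxy-2,4,8-trimethylnon-2-enal | COc1cc(Br)c(OC)c(c1)[C@H](O[Si](C)(C)C(C)(C)C)[C@@H](C)C[C@H](OC)[C@H](OC)[C@@H](C)/C=C(\C)C=O | intermediate
26 | Z trichlorotitanium enolate of 1 | C/C=C(\O[Ti](Cl)(Cl)Cl)N1[C@H](Cc2ccccc2)COC1=O | intermediate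
27 | (R)-4-benzyl-3-[(2R,3R,4E,6S,7R,8S,10S,11R)-11-(3-bromo-2,5-dimethoxyphenyl)-11-(tert-butyldimethylsilyloxy)-3-hydroxy-7,8-dimethoxy-2,4,6,10-tetramethylundec-4-enoyl]-1,3-oxazolidin-2-one | COc1cc(Br)c(OC)c(c1)[C@H](O[Si](C)(C)C(C)(C)C)[C@@H](C)C[C@H](OC)[C@H](OC)[C@@H](C)/C=C(\C)[C@H](O)[C@@H](C)C(=O)N1[C@H](Cc2ccccc2)COC1=O | intermediate
28 | 3-O-triethylsilyl ether of 27 | COc1cc(Br)c(OC)c(c1)[C@H](O[Si](C)(C)C(C)(C)C)[C@@H](C)C[C@H](OC)[C@H](OC)[C@@H](C)/C=C(\C)[C@H](O[Si](CC)(CC)CC)[C@@H](C)C(=O)N1[C@H](Cc2ccccc2)COC1=O | intermediate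
29 | (2S,3R,4E,6S,7R,8S,10S,11R)-11-(3-bromo-2,5-dimethoxyphenyl)-11-(tert-butyldimethylsilyloxy)-7,8-dimethoxy-2,4,6,10-tetramethyl-3-(triethylsilyloxy)undec-4-en-1-ol | COc1cc(Br)c(OC)c(c1)[C@H](O[Si](C)(C)C(C)(C)C)[C@@H](C)C[C@H](OC)[C@H](OC)[C@@H](C)/C=C(\C)[C@H](O[Si](CC)(CC)CC)[C@@H](C)CO | intermediate
30 | (2R,3R,4E,6S,7R,8S,10S,11R)-11-(3-bromo-2,5-dimethoxyphenyl)-11-(tert-butyldimethylsilyloxy)-7,8-dimethoxy-2,4,6,10-tetramethyl-3-(triethylsilyloxy)undec-4-enal | COc1cc(Br)c(OC)c(c1)[C@H](O[Si](C)(C)C(C)(C)C)[C@@H](C)C[C@H](OC)[C@H](OC)[C@@H](C)/C=C(\C)[C@H](O[Si](CC)(CC)CC)[C@@H](C)C=O | intermediate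
31 | methyl (2Z,4S,5R,6E,8S,9R,10S,12S,13R)-13-(3-bromo-2,5-dimethoxyphenyl)-13-(tert-butyldimethylsilyloxy)-9,10-dimethoxy-4,6,8,12-tetramethyl-5-(triethylsilyloxy)trideca-2,6-dienoate | COc1cc(Br)c(OC)c(c1)[C@H](O[Si](C)(C)C(C)(C)C)[C@@H](C)C[C@H](OC)[C@H](OC)[C@@H](C)/C=C(\C)[C@H](O[Si](CC)(CC)CC)[C@@H](C)\C=C/C(=O)OC | intermediate
32 | (2Z,4S,5R,6E,8S,9R,10S,12S,13R)-13-(3-bromo-2,5-dimethoxyphenyl)-13-(tert-butyldimethylsilyloxy)-9,10-dimethoxy-4,6,8,12-tetramethyl-5-(triethylsilyloxy)trideca-2,6-dien-1-ol | COc1cc(Br)c(OC)c(c1)[C@H](O[Si](C)(C)C(C)(C)C)[C@@H](C)C[C@H](OC)[C@H](OC)[C@@H](C)/C=C(\C)[C@H](O[Si](CC)(CC)CC)[C@@H](C)\C=C/CO | intermediate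
33 | (2Z,4S,5R,6E,8S,9R,10S,12S,13R)-13-(3-bromo-2,5-dimethoxyphenyl)-13-(tert-butyldimethylsilyloxy)-9,10-dimethoxy-4,6,8,12-tetramethyl-5-(triethylsilyloxy)trideca-2,6-dienal | COc1cc(Br)c(OC)c(c1)[C@H](O[Si](C)(C)C(C)(C)C)[C@@H](C)C[C@H](OC)[C@H](OC)[C@@H](C)/C=C(\C)[C@H](O[Si](CC)(CC)CC)[C@@H](C)\C=C/C=O | intermediate
34 | ethyl (2E,4Z,6S,7R,8E,10S,11R,12S,14S,15R)-15-(3-bromo-2,5-dimethoxyphenyl)-15-(tert-butyldimethylsilyloxy)-11,12-dimethoxy-2,6,8,10,14-pentamethyl-7-(triethylsilyloxy)pentadeca-2,4,8-trienoate | COc1cc(Br)c(OC)c(c1)[C@H](O[Si](C)(C)C(C)(C)C)[C@@H](C)C[C@H](OC)[C@H](OC)[C@@H](C)/C=C(\C)[C@H](O[Si](CC)(CC)CC)[C@@H](C)\C=C/C=C(\C)C(=O)OCC | intermediate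
35 | the carboxylic acid of 34 (pentadeca-2,4,8-trienoic acid; same descriptors) | COc1cc(Br)c(OC)c(c1)[C@H](O[Si](C)(C)C(C)(C)C)[C@@H](C)C[C@H](OC)[C@H](OC)[C@@H](C)/C=C(\C)[C@H](O[Si](CC)(CC)CC)[C@@H](C)\C=C/C=C(\C)C(O)=O | intermediate
36 | isobutyl carbonic mixed anhydride of 35 | COc1cc(Br)c(OC)c(c1)[C@H](O[Si](C)(C)C(C)(C)C)[C@@H](C)C[C@H](OC)[C@H](OC)[C@@H](C)/C=C(\C)[C@H](O[Si](CC)(CC)CC)[C@@H](C)\C=C/C=C(\C)C(=O)OC(=O)OCC(C)C | intermediate
37 | the primary amide of 35 (pentadeca-2,4,8-trienamide; same descriptors) | COc1cc(Br)c(OC)c(c1)[C@H](O[Si](C)(C)C(C)(C)C)[C@@H](C)C[C@H](OC)[C@H](OC)[C@@H](C)/C=C(\C)[C@H](O[Si](CC)(CC)CC)[C@@H](C)\C=C/C=C(\C)C(N)=O | intermediate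
38 | 19-membered macrolactam; 18,21-dimethoxyarene; 15-O-tert-butyldimethylsilyl; 7-O-triethylsilyl (2E,4Z,8E; 6S,7R,10S,11R,12S,14S,15R) | CO[C@H]1[C@@H](OC)C[C@H](C)[C@@H](O[Si](C)(C)C(C)(C)C)c2cc(OC)cc(NC(=O)/C(C)=C/C=C\[C@H](C)[C@@H](O[Si](CC)(CC)CC)/C(C)=C/[C@@H]1C)c2OC | intermediate
39 | 7-hydroxy macrolactam; 18,21-dimethoxyarene; 15-O-tert-butyldimethylsilyl | CO[C@H]1[C@@H](OC)C[C@H](C)[C@@H](O[Si](C)(C)C(C)(C)C)c2cc(OC)cc(NC(=O)/C(C)=C/C=C\[C@H](C)[C@@H](O)/C(C)=C/[C@@H]1C)c2OC | intermediate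
40 | 7-O-(N-trichloroacetylcarbamoyl) macrolactam | CO[C@H]1[C@@H](OC)C[C@H](C)[C@@H](O[Si](C)(C)C(C)(C)C)c2cc(OC)cc(NC(=O)/C(C)=C/C=C\[C@H](C)[C@@H](OC(=O)NC(=O)C(Cl)(Cl)Cl)/C(C)=C/[C@@H]1C)c2OC | intermediate
41 | 7-O-carbamoyl macrolactam; 18,21-dimethoxyarene; 15-O-tert-butyldimethylsilyl | CO[C@H]1[C@@H](OC)C[C@H](C)[C@@H](O[Si](C)(C)C(C)(C)C)c2cc(OC)cc(NC(=O)/C(C)=C/C=C\[C@H](C)[C@@H](OC(N)=O)/C(C)=C/[C@@H]1C)c2OC | intermediate
42 | 15-O-tert-butyldimethylsilyl ether of the target quinone | CO[C@H]1[C@@H](OC)C[C@H](C)[C@@H](O[Si](C)(C)C(C)(C)C)C2=CC(=O)C=C(NC(=O)/C(C)=C/C=C\[C@H](C)[C@@H](OC(N)=O)/C(C)=C/[C@@H]1C)C2=O | intermediate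
43 | CNP0557283.1 | CO[C@H]1[C@@H](OC)C[C@H](C)[C@@H](O)C2=CC(=O)C=C(NC(=O)/C(C)=C/C=C\[C@H](C)[C@@H](OC(N)=O)/C(C)=C/[C@@H]1C)C2=O | target

**Step count**

Total: 29 steps (step 6 is run as two operations with one purification). Longest linear sequence: 28 steps (steps 1–8 and 10–29; step 9 is the arene branch).

**Steps most likely to fail**

Step 6. The ketyl may add with poor facial selectivity, because chelation of samarium by the C11 methoxy oxygen would favour the 11,12-syn lactone. It may also dimerise to the pinacol, or lose methoxide after over-reduction. The fallback sets out from 9 and forms the C12–C13 bond by a reagent-controlled polar addition. Brown methallylation with B-(2-methylallyl)diisopinocampheylborane, made from (−)-B-methoxydiisopinocampheylborane and 2-methylallylmagnesium chloride (the antipode expected to attack the Si face of the aldehyde), should give homoallylic alcohol F1. Hydroboration of the 1,1-disubstituted alkene with 9-borabicyclo[3.3.1]nonane and oxidation with NaOH/H2O2 should give diol F2 as a C14 mixture. Oxidative lactonisation with 2,2,6,6-tetramethylpiperidin-1-oxyl (cat.) and PhI(OAc)2 closes the same ring as epimer mixture 12. The enolate protonation of step 6 then converges on 14, where the route is rejoined.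

Step 11. The catalyst-controlled hydride delivery is opposed by the Felkin preference of the α-methyl ketone and by the ortho-methoxy group, so the syn to anti selectivity at C15 may erode. The fallback sets out from 16 and makes the C15 carbinol by addition and not by reduction. i-Bu2AlH (THF, −78 °C) should reduce the Weinreb amide to aldehyde F3. Addition of aryllithium 19 (prepared as in step 10) at −78 °C then follows the Felkin–Anh model, which for an α-methyl aldehyde gives the 14,15-syn alcohol, and the route is rejoined at 21. The minor epimer could be oxidised to 20 and recycled.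

Step 25. Ring closure at 100 °C under base may give oligomers, isomerise the 4Z double bond, or stall at the hindered bromide ortho to a methoxy group. The fallback sets out from 34 and closes the ring by amide bond formation. Buchwald–Hartwig amination of the aryl bromide with benzophenone imine (Pd2(dba)3, 2,2′-bis(diphenylphosphino)-1,1′-binaphthyl, Cs2CO3, toluene, 80 °C) should give imine F4. Cleavage with NH2OH·HCl/NaOAc in MeOH gives aniline ester F5, and LiOH hydrolysis gives amino acid F6. Macrolactamisation with bis(2-oxo-3-oxazolidinyl)phosphinic chloride and i-Pr2NEt in toluene at high dilution then gives 38, where the route is rejoined.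

**Further compounds**

F1 | step 6 | (2S,3R,4S)-3-methoxy-1-[(4-methoxybenzyl)oxy]-2,6-dimethylhept-6-en-4-ol | C=C(C)C[C@H](O)[C@H](OC)[C@@H](C)COCc1ccc(OC)cc1
F2 | step 6 | (4S,5R,6S)-5-methoxy-7-[(4-methoxybenzyl)oxy]-2,6-dimethylheptane-1,4-diol (both C2 epimers) | OCC(C)C[C@H](O)[C@H](OC)[C@@H](C)COCc1ccc(OC)cc1
F3 | step 11 | (2S,4S,5R,6S)-4,5-dimethoxy-7-[(4-methoxybenzyl)oxy]-2,6-dimethylheptanal | O=C[C@@H](C)C[C@H](OC)[C@H](OC)[C@@H](C)COCc1ccc(OC)cc1
F4 | step 25 | N-(diphenylmethylene)aniline analogue of 34 (bromine replaced by N=CPh2) | COc1cc(N=C(c2ccccc2)c2ccccc2)c(OC)c(c1)[C@H](O[Si](C)(C)C(C)(C)C)[C@@H](C)C[C@H](OC)[C@H](OC)[C@@H](C)/C=C(\C)[C@H](O[Si](CC)(CC)CC)[C@@H](C)\C=C/C=C(\C)C(=O)OCC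
F5 | step 25 | aniline ethyl ester (bromine of 34 replaced by NH2) | COc1cc(N)c(OC)c(c1)[C@H](O[Si](C)(C)C(C)(C)C)[C@@H](C)C[C@H](OC)[C@H](OC)[C@@H](C)/C=C(\C)[C@H](O[Si](CC)(CC)CC)[C@@H](C)\C=C/C=C(\C)C(=O)OCC
F6 | step 25 | amino acid (aniline and free carboxylic acid) | COc1cc(N)c(OC)c(c1)[C@H](O[Si](C)(C)C(C)(C)C)[C@@H](C)C[C@H](OC)[C@H](OC)[C@@H](C)/C=C(\C)[C@H](O[Si](CC)(CC)CC)[C@@H](C)\C=C/C=C(\C)C(O)=O
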